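**Plan**
Retrosynthesis: the two silyl ethers on the catechol of ring B are cut first. Then the O1–C2 ether bond and the C3–C4 bond of ring C are cut together, which leaves a geranylated salicylaldehyde (ring A, O1 as free phenol, C4 as CHO) and a racemic aryl epoxy sulfone that acts as a C2–C3 1,2-dielectrophile. The geranyl ether and the Darzens C–C bond are cut last.
Enabling feature: C3 is a carbinol next to the C4 aryl ketone (an acyloin, reachable redox-neutrally from two aldehydes). C2 is benzylic and bound to O1 and C3, so it is acidic and stereolabile while C3 is an aldehyde.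
Forward: ring A is geranylated (step 1); the ring B aldehyde is silylated and turned into the epoxy sulfone (steps 2 and 3); ring C is closed between the two preformed arenes (step 4); fluoride frees the catechol (step 5).
Stereochemistry: C3 comes from the chiral triazolium carbene catalyst, C2 from dynamic kinetic resolution of the racemising aldehyde (2,3-trans), and the E geranyl alkene is bought in.

Key step: step 4

Assumption: the (5aR,10bS) enantiomer of the aminoindanol-derived triazolium salt is taken to be the one that leads to 3R; the sense of induction cannot be predicted with certainty for this substrate, and the equally available (5aS,10bR) antipode would take its place if it proves opposite.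

**Route**

Step 1
Reactants: 1 2,4-dihydroxybenzaldehyde; 2 geranyl bromide [(2E)-1-bromo-3,7-dimethylocta-2,6-diene]
Product: 3 4-{[(2E)-3,7-dimethylocta-2,6-dien-1-yl]oxy}-2-hydroxybenzaldehyde
Conditions: K2CO3 (1.0 equiv), acetone, rt to 40 °C
Reagents that add atoms: none
Why: Williamson ether synthesis, in which the 2-OH is held in a hydrogen bond to the formyl group and is the less acidic and less nucleophilic phenol under one equivalent of weak base, so the allylic bromide should alkylate the 4-OH by SN2 and leave the E alkene untouched.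

Step 2
Reactants: 4 3,4-dihydroxybenzaldehyde
Product: 5 3,4-bis[(triisopropylsilyl)oxy]benzaldehyde
Conditions: TIPSCl (2.4 equiv), imidazole (5 equiv), DMF, rt
Reagents that add atoms: triisopropylsilyl chloride, CC(C)[Si](Cl)(C(C)C)C(C)C
Why: Imidazole-promoted silylation of both phenols, with the bulky triisopropylsilyl group chosen because it should resist the bases of steps 3 and 4 and leave with fluoride without harm to the geranyl ether.

Step 3
Reactants: 5 3,4-bis[(triisopropylsilyl)oxy]benzaldehyde; 6 chloromethyl phenyl sulfone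
Product: 8 rac-trans-2-{3,4-bis[(triisopropylsilyl)oxy]phenyl}-3-(phenylsulfonyl)oxirane, via chlorohydrin alkoxide 7 (not isolated)
Conditions: KN(SiMe3)2 (1.1 equiv) added to 5 and 6, THF, −78 °C to 0 °C
Reagents that add atoms: none
Why: Darzens condensation, in which the α-chloro-α-sulfonyl carbanion adds to the aldehyde and the chlorohydrin alkoxide closes by intramolecular SN2 to the trans epoxy sulfone; the product is racemic by design, because both of its stereocentres are erased or reset in step 4.

Step 4
Reactants: 3 4-{[(2E)-3,7-dimethylocta-2,6-dien-1-yl]oxy}-2-hydroxybenzaldehyde; 8 rac-trans-2-{3,4-bis[(triisopropylsilyl)oxy]phenyl}-3-(phenylsulfonyl)oxirane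
Product: 10 (2R,3R)-2-{3,4-bis[(triisopropylsilyl)oxy]phenyl}-7-{[(2E)-3,7-dimethylocta-2,6-dien-1-yl]oxy}-3-hydroxy-2,3-dihydro-4H-chromen-4-one, via dialdehyde 9 (not isolated)
Conditions: 8 (1.05 equiv), K2CO3 (1.5 equiv), MeCN, 4 Å MS, Ar, 40 °C; then (5aR,10bS)-2-(pentafluorophenyl)-5a,10b-dihydro-4H,6H-indeno[2,1-b][1,2,4]triazolo[4,3-d][1,4]oxazin-2-ium tetrafluoroborate (15 mol%), rt, same pot
Reagents that add atoms: none
Why: Proposed new method: under carbonate the phenoxide of 3 should open 8 at the benzylic epoxide carbon (SN2 at the sulfonyl-bearing carbon is disfavoured), and the α-sulfonyl alkoxide then expels benzenesulfinate, which forges O1–C2 and unmasks C3 as an aldehyde in dialdehyde 9; the triazolylidene carbene then adds to the aromatic aldehyde, and the derived acyl-anion equivalent (Breslow intermediate) attacks the C3 aldehyde to forge C4–C3 and deliver the C3 carbinol and the C4 ketone at the right oxidation level without any redox reagent. The closest known reaction types are the opening of α,β-epoxy sulfones by heteroatom nucleophiles to α-substituted aldehydes and the carbene-catalysed intramolecular crossed benzoin reaction of 2-(2-oxoalkoxy)benzaldehydes to 3-hydroxychroman-4-ones, which are merged here and run as a dynamic kinetic resolution. Ring C closes in the 6-exo-trig mode, by attack of C4 on the exocyclic C3=O. C3 is controlled by the chiral triazolium scaffold, which blocks one face of the acyl-anion equivalent, whereas C2 is controlled by dynamic kinetic resolution: the C2–H of 9 is alpha to the aldehyde, benzylic and alpha to oxygen, so the two enantiomers of 9 should interconvert through the enolate faster than they cyclise, and the chair-like transition state with the C2 aryl group equatorial and anti to the developing C3–O bond should lead from both to the 2,3-trans (2R,3R) product. The step needs regioselective epoxide opening, secured by the sulfonyl group and the electron-rich ring B, and chemoselective carbene engagement of the aromatic aldehyde over the aliphatic one, whose adduct could eliminate the aryloxy group; the α,α-disubstitution at C2 and the electron-poor N-pentafluorophenyl catalyst, which favours benzoin over redox pathways, should secure this.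

Step 5
Reactants: 10 (2R,3R)-2-{3,4-bis[(triisopropylsilyl)oxy]phenyl}-7-{[(2E)-3,7-dimethylocta-2,6-dien-1-yl]oxy}-3-hydroxy-2,3-dihydro-4H-chromen-4-one
Product: 11 (2R,3R)-2-(3,4-dihydroxyphenyl)-7-{[(2E)-3,7-dimethylocta-2,6-dien-1-yl]oxy}-3-hydroxy-2,3-dihydro-4H-chromen-4-one
Conditions: Bu4NF (2.5 equiv), AcOH (2.5 equiv), THF, 0 °C, Ar
Reagents that add atoms: none
Why: Fluoride-mediated cleavage of the two aryl silyl ethers, buffered with acetic acid so that the acyloin and the catechol are not kept as free phenoxides, should leave C2, C3 and the geranyl ether untouched; the 2,3-trans arrangement is also the thermodynamically preferred one, so any reversible ring-opening at C2 through the quinone methide of the freed 4'-phenol should return the same isomer.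

**Compound list**

1 | 2,4-dihydroxybenzaldehyde | O=Cc1ccc(O)cc1O | starting material
2 | geranyl bromide, (2E)-1-bromo-3,7-dimethylocta-2,6-diene | CC(C)=CCC/C(C)=C/CBr | starting material
3 | 4-{[(2E)-3,7-dimethylocta-2,6-dien-1-yl]oxy}-2-hydroxybenzaldehyde | CC(C)=CCC/C(C)=C/COc1ccc(C=O)c(O)c1 | intermediate
4 | 3,4-dihydroxybenzaldehyde | O=Cc1ccc(O)c(O)c1 | starting material
5 | 3,4-bis[(triisopropylsilyl)oxy]benzaldehyde | O=Cc1ccc(O[Si](C(C)C)(C(C)C)C(C)C)c(O[Si](C(C)C)(C(C)C)C(C)C)c1 | intermediate
6 | chloromethyl phenyl sulfone | ClCS(=O)(=O)c1ccccc1 | starting material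
7 | 2-chloro-1-{3,4-bis[(triisopropylsilyl)oxy]phenyl}-2-(phenylsulfonyl)ethan-1-ol, present as its potassium alkoxide (racemic, mixture of diastereomers, not isolated) | OC(c1ccc(O[Si](C(C)C)(C(C)C)C(C)C)c(O[Si](C(C)C)(C(C)C)C(C)C)c1)C(Cl)S(=O)(=O)c1ccccc1 | intermediate
8 | rac-trans-2-{3,4-bis[(triisopropylsilyl)oxy]phenyl}-3-(phenylsulfonyl)oxirane (racemate, one enantiomer drawn) | CC(C)[Si](C(C)C)(C(C)C)Oc1ccc(cc1O[Si](C(C)C)(C(C)C)C(C)C)[C@@H]2O[C@H]2S(=O)(=O)c3ccccc3 | intermediate
9 | 2-(1-{3,4-bis[(triisopropylsilyl)oxy]phenyl}-2-oxoethoxy)-4-{[(2E)-3,7-dimethylocta-2,6-dien-1-yl]oxy}benzaldehyde (racemic, stereolabile, not isolated) | CC(C)=CCC/C(C)=C/COc1ccc(C=O)c(OC(C=O)c2ccc(O[Si](C(C)C)(C(C)C)C(C)C)c(O[Si](C(C)C)(C(C)C)C(C)C)c2)c1 | intermediate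
10 | (2R,3R)-2-{3,4-bis[(triisopropylsilyl)oxy]phenyl}-7-{[(2E)-3,7-dimethylocta-2,6-dien-1-yl]oxy}-3-hydroxy-2,3-dihydro-4H-chromen-4-one | CC(C)=CCC/C(C)=C/COc1ccc2c(c1)O[C@H](c1ccc(O[Si](C(C)C)(C(C)C)C(C)C)c(O[Si](C(C)C)(C(C)C)C(C)C)c1)[C@@H](O)C2=O | intermediate
11 | (2R,3R)-2-(3,4-dihydroxyphenyl)-7-{[(2E)-3,7-dimethylocta-2,6-dien-1-yl]oxy}-3-hydroxy-2,3-dihydro-4H-chromen-4-one | CC(C)=CCC/C(C)=C/COc1ccc2c(c1)O[C@H](c1ccc(O)c(O)c1)[C@@H](O)C2=O | target

**Step count**

Total step count: 5
Longest linear sequence: 4 steps (4 → 5 → 8 → 10 → 11; steps 2, 3, 4, 5)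

**Steps most likely to fail**

1. Step 4 (Proposed new method). The carbene may engage the aliphatic aldehyde of 9 and trigger loss of the aryloxy group (redox esterification in place of benzoin closure). Enolisation at C2 may also be too slow for stereoconvergence, which would give poor diastereocontrol, and the acyloin may epimerise at C3 under the base. The fallback uses known chemistry (the chalcone epoxide route); it sets out from 3 and 5 and comes back to the route at 11. Silylation of 3 (TIPSCl, imidazole, DMF) should give 4-{[(2E)-3,7-dimethylocta-2,6-dien-1-yl]oxy}-2-[(triisopropylsilyl)oxy]benzaldehyde F1. Addition of MeMgBr (THF, 0 °C) should give the racemic benzylic alcohol F2, and Dess–Martin periodinane (CH2Cl2, rt) the acetophenone F3. Its lithium enolate (LiN(SiMe3)2, THF, −78 °C) adds to 5 to give the aldol adduct F4, which is dehydrated (MsCl, Et3N, then DBU) to the E chalcone F5. Juliá–Colonna epoxidation (poly-L-leucine, urea–H2O2, DBU, THF) should give the (αR,βS)-epoxy ketone F6 and leave the electron-rich geranyl alkenes alone, since the oxidant is nucleophilic. Bu4NF/AcOH (THF, 0 °C) then removes the three silyl groups, and the freed 2'-phenol opens the epoxide at the benzylic carbon with inversion (6-endo) to give 11 directly.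

2. Step 3. The α-chloro sulfonyl carbanion may decompose before it adds, the aryl silyl ethers may be attacked by the base, and the electron-rich aryl epoxide may open during isolation. The fallback sets out from 5 and comes back at 8. Horner–Wadsworth–Emmons olefination of 5 with diethyl [(phenylsulfonyl)methyl]phosphonate (NaH, THF, 0 °C to rt) should give (E)-2-{3,4-bis[(triisopropylsilyl)oxy]phenyl}ethenyl phenyl sulfone F7. Nucleophilic epoxidation of this vinyl sulfone with lithium tert-butyl peroxide (t-BuOOH, n-BuLi, THF, −20 °C) should then give 8 under conditions without a carbenoid.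

3. Step 1. Over-alkylation at the hydrogen-bonded 2-OH and C-alkylation of the resorcinol ring by the allylic bromide may erode the regioselectivity. The fallback sets out from 1 and comes back at 3: Mitsunobu etherification of 1 with geraniol (PPh3, diisopropyl azodicarboxylate, THF, 0 °C) replaces phenoxide alkylation by a redox condensation under neutral conditions, in which only the more acidic, unchelated 4-OH should react; it makes no new compound.

**Further compounds**

F1 | step 4 | 4-{[(2E)-3,7-dimethylocta-2,6-dien-1-yl]oxy}-2-[(triisopropylsilyl)oxy]benzaldehyde | CC(C)=CCC/C(C)=C/COc1ccc(C=O)c(O[Si](C(C)C)(C(C)C)C(C)C)c1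
F2 | step 4 | 1-(4-{[(2E)-3,7-dimethylocta-2,6-dien-1-yl]oxy}-2-[(triisopropylsilyl)oxy]phenyl)ethan-1-ol (racemic) | CC(C)=CCC/C(C)=C/COc1ccc(C(C)O)c(O[Si](C(C)C)(C(C)C)C(C)C)c1
F3 | step 4 | 1-(4-{[(2E)-3,7-dimethylocta-2,6-dien-1-yl]oxy}-2-[(triisopropylsilyl)oxy]phenyl)ethan-1-one | CC(C)=CCC/C(C)=C/COc1ccc(C(C)=O)c(O[Si](C(C)C)(C(C)C)C(C)C)c1
F4 | step 4 | 3-{3,4-bis[(triisopropylsilyl)oxy]phenyl}-1-(4-{[(2E)-3,7-dimethylocta-2,6-dien-1-yl]oxy}-2-[(triisopropylsilyl)oxy]phenyl)-3-hydroxypropan-1-one (racemic) | CC(C)=CCC/C(C)=C/COc1ccc(C(=O)CC(O)c2ccc(O[Si](C(C)C)(C(C)C)C(C)C)c(O[Si](C(C)C)(C(C)C)C(C)C)c2)c(O[Si](C(C)C)(C(C)C)C(C)C)c1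
F5 | step 4 | (2E)-3-{3,4-bis[(triisopropylsilyl)oxy]phenyl}-1-(4-{[(2E)-3,7-dimethylocta-2,6-dien-1-yl]oxy}-2-[(triisopropylsilyl)oxy]phenyl)prop-2-en-1-one | CC(C)=CCC/C(C)=C/COc1ccc(C(=O)/C=C/c2ccc(O[Si](C(C)C)(C(C)C)C(C)C)c(O[Si](C(C)C)(C(C)C)C(C)C)c2)c(O[Si](C(C)C)(C(C)C)C(C)C)c1
F6 | step 4 | [(2R,3S)-3-{3,4-bis[(triisopropylsilyl)oxy]phenyl}oxiran-2-yl](4-{[(2E)-3,7-dimethylocta-2,6-dien-1-yl]oxy}-2-[(triisopropylsilyl)oxy]phenyl)methanone | CC(C)=CCC/C(C)=C/COc1ccc(C(=O)[C@@H]2O[C@H]2c3ccc(O[Si](C(C)C)(C(C)C)C(C)C)c(O[Si](C(C)C)(C(C)C)C(C)C)c3)c(O[Si](C(C)C)(C(C)C)C(C)C)c1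
F7 | step 3 | (E)-2-{3,4-bis[(triisopropylsilyl)oxy]phenyl}ethenyl phenyl sulfone | O=S(=O)(/C=C/c1ccc(O[Si](C(C)C)(C(C)C)C(C)C)c(O[Si](C(C)C)(C(C)C)C(C)C)c1)c1ccccc1
F0 | step 1 | none | none
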